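**Retrosynthetic overview**
- The target is reached from a 4‑silyl, bis‑MOM‑protected arylnaphthalene by one acid step (protodesilylation and MOM removal).
- Key step: ring B (the dimethyl‑bearing ring) is built last by a Larock‑type palladium‑catalysed carboannulation of a 2,2‑diarylvinyl triflate with 1‑(trimethylsilyl)propyne, closing onto an aryl C–H bond. This replaces the usual biaryl Suzuki coupling or Friedel–Crafts cyclodehydration.
- The vinyl triflate carries two identical syringyl groups, so all four ortho C–H bonds give the same naphthalene; the ring that does not cyclise becomes the pendant aryl group.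
- The vinyl triflate comes from 1,1‑bis(syringyl)acetone, made in one step from two molecules of 2,6‑dimethoxyphenol and methylglyoxal.
- Ring order: both oxygenated benzene rings are bought; ring B is the only ring formed.

Assumption: the target has no stereocentre and its aryl–naphthyl axis carries a symmetric aryl group, so it is achiral; "single enantiomer" is taken to mean the compound as drawn.

**Step 1**
Reactants: 1 2,6-dimethoxyphenol (3 equiv used, 2 equiv react); 2 methylglyoxal (2-oxopropanal, 40 wt % in water)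
Product: 4 1,1-bis(4-hydroxy-3,5-dimethoxyphenyl)propan-2-one, via hydroxyketone 3 (not isolated)
Conditions: H2SO4 (cat.), AcOH, 40 °C, N2
Reagents that add atoms: none
Why: Acid‑catalysed hydroxyalkylation then Friedel–Crafts arylation (bisphenol‑type condensation): the aldehyde carbon of 2 is the most electrophilic site, the free OH of 1 directs attack to its para position (both ortho positions carry OMe), and benzylic alcohol 3 ionises to a para‑quinone‑methide‑like cation that a second molecule of 1 captures; 4 is achiral.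

**Step 2**
Reactants: 4 1,1-bis(4-hydroxy-3,5-dimethoxyphenyl)propan-2-one
Product: 5 1,1-bis[3,5-dimethoxy-4-(methoxymethoxy)phenyl]propan-2-one
Conditions: MOMCl (3 equiv), i-Pr2NEt (4 equiv), CH2Cl2, 0 °C → rt
Reagents that add atoms: chloromethyl methyl ether (MOMCl), COCCl
Why: Standard phenol O‑alkylation (MOM ether formation); the amine base is too weak to enolise the ketone, and no stereocentre is involved.

**Step 3**
Reactants: 5 1,1-bis[3,5-dimethoxy-4-(methoxymethoxy)phenyl]propan-2-one
Product: 7 1,1-bis[3,5-dimethoxy-4-(methoxymethoxy)phenyl]prop-1-en-2-yl trifluoromethanesulfonate, via potassium enolate 6 (not isolated)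
Conditions: KN(SiMe3)2 (1.0 equiv), THF, −78 → 0 °C (equilibrate); then PhNTf2 (1.1 equiv), 0 °C → rt
Reagents that add atoms: N-phenylbis(trifluoromethanesulfonimide) (PhNTf2), O=S(=O)(N(c1ccccc1)S(=O)(=O)C(F)(F)F)C(F)(F)F
Why: Enol triflate synthesis under equilibrating conditions: the doubly benzylic methine is far more acidic than the methyl group and gives the fully conjugated enolate 6, which is O‑triflated; the two aryl groups are identical, so no alkene geometry arises.

**Step 4**
Reactants: 7 1,1-bis[3,5-dimethoxy-4-(methoxymethoxy)phenyl]prop-1-en-2-yl trifluoromethanesulfonate; 8 trimethyl(prop-1-yn-1-yl)silane (1-(trimethylsilyl)propyne, 3 equiv)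
Product: 11 {4-[3,5-dimethoxy-4-(methoxymethoxy)phenyl]-6,8-dimethoxy-7-(methoxymethoxy)-2,3-dimethylnaphthalen-1-yl}trimethylsilane, via vinylpalladium chloride 9 (not isolated), via dienylpalladium chloride 10 (not isolated)
Conditions: Pd(OAc)2 (10 mol %), LiCl (1.5 equiv), NaOAc (3 equiv), DMF, 100 °C, sealed tube
Reagents that add atoms: none
Why: Larock‑type carboannulation of an internal alkyne by an aryl‑substituted vinylic triflate: oxidative addition of 7 to zerovalent palladium (formed in situ from Pd(OAc)2) gives 9, syn‑carbopalladation of 8 puts the vinyl group on the methyl‑bearing carbon and palladium on the bulkier silyl‑bearing carbon (10), and acetate‑assisted C–H palladation of the cis aryl ring (at a position ortho and para to OMe) followed by reductive elimination closes ring B; the four ortho C–H bonds are equivalent and no stereocentre is formed.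

**Step 5**
Reactants: 11 {4-[3,5-dimethoxy-4-(methoxymethoxy)phenyl]-6,8-dimethoxy-7-(methoxymethoxy)-2,3-dimethylnaphthalen-1-yl}trimethylsilane
Product: 13 sacidumlignan A, 5-(4-hydroxy-3,5-dimethoxyphenyl)-1,3-dimethoxy-6,7-dimethylnaphthalen-2-ol, via desilylated bis-MOM naphthalene 12 (not isolated)
Conditions: HCl (3 M in MeOH), MeOH/THF, 50 °C, argon
Reagents that add atoms: none
Why: Acid‑mediated ipso‑protodesilylation (fast at this electron‑rich naphthalene position, helped by relief of peri strain between SiMe3 and OMe) then MOM acetal methanolysis, with methanol trapping the methoxymethyl cation as dimethoxymethane so the electron‑rich rings are not re‑alkylated; the methyl ethers are stable and the product is achiral.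

**Compound list**
1 | 2,6-dimethoxyphenol (syringol) | COc1cccc(OC)c1O | starting material
2 | methylglyoxal (2-oxopropanal, 40 wt % aqueous) | CC(=O)C=O | starting material
3 | 1-hydroxy-1-(4-hydroxy-3,5-dimethoxyphenyl)propan-2-one (racemic, transient) | CC(=O)C(O)c1cc(OC)c(O)c(OC)c1 | intermediate
4 | 1,1-bis(4-hydroxy-3,5-dimethoxyphenyl)propan-2-one | CC(=O)C(c1cc(OC)c(O)c(OC)c1)c1cc(OC)c(O)c(OC)c1 | intermediate
5 | 1,1-bis[3,5-dimethoxy-4-(methoxymethoxy)phenyl]propan-2-one | CC(=O)C(c1cc(OC)c(OCOC)c(OC)c1)c1cc(OC)c(OCOC)c(OC)c1 | intermediate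
6 | potassium 1,1-bis[3,5-dimethoxy-4-(methoxymethoxy)phenyl]prop-1-en-2-olate | CC([O-])=C(c1cc(OC)c(OCOC)c(OC)c1)c1cc(OC)c(OCOC)c(OC)c1.[K+] | intermediate
7 | 1,1-bis[3,5-dimethoxy-4-(methoxymethoxy)phenyl]prop-1-en-2-yl trifluoromethanesulfonate | CC(OS(=O)(=O)C(F)(F)F)=C(c1cc(OC)c(OCOC)c(OC)c1)c1cc(OC)c(OCOC)c(OC)c1 | intermediate
8 | trimethyl(prop-1-yn-1-yl)silane (1-(trimethylsilyl)propyne) | CC#C[Si](C)(C)C | starting material
9 | chloro{1,1-bis[3,5-dimethoxy-4-(methoxymethoxy)phenyl]prop-1-en-2-yl}palladium (solvent ligands omitted) | CC([Pd]Cl)=C(c1cc(OC)c(OCOC)c(OC)c1)c1cc(OC)c(OCOC)c(OC)c1 | intermediate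
10 | chloro{(1Z)-4,4-bis[3,5-dimethoxy-4-(methoxymethoxy)phenyl]-2,3-dimethyl-1-(trimethylsilyl)buta-1,3-dien-1-yl}palladium (solvent ligands omitted) | C[Si](C)(C)/C([Pd]Cl)=C(\C)C(C)=C(c1cc(OC)c(OCOC)c(OC)c1)c1cc(OC)c(OCOC)c(OC)c1 | intermediate
11 | {4-[3,5-dimethoxy-4-(methoxymethoxy)phenyl]-6,8-dimethoxy-7-(methoxymethoxy)-2,3-dimethylnaphthalen-1-yl}trimethylsilane | COCOc1c(OC)cc(-c2c(C)c(C)c([Si](C)(C)C)c3c(OC)c(OCOC)c(OC)cc23)cc1OC | intermediate
12 | 5-[3,5-dimethoxy-4-(methoxymethoxy)phenyl]-1,3-dimethoxy-2-(methoxymethoxy)-6,7-dimethylnaphthalene | COCOc1c(OC)cc(-c2c(C)c(C)cc3c(OC)c(OCOC)c(OC)cc23)cc1OC | intermediate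
13 | sacidumlignan A, 5-(4-hydroxy-3,5-dimethoxyphenyl)-1,3-dimethoxy-6,7-dimethylnaphthalen-2-ol (achiral) | COc1cc(-c2c(C)c(C)cc3c(OC)c(O)c(OC)cc23)cc(OC)c1O | target

**Totals**
Total step count: 5. Longest linear sequence: 5 steps (1 and 2 to 13).

**Steps most likely to fail, with fallbacks**

Step 4 (carboannulation). The tetrasubstituted vinyl triflate is hindered, the new bond is formed next to a peri OMe with a bulky silyl group, and vinyl‑to‑aryl palladium migration could scramble the alkyne regiochemistry. Any 11 that loses silicon in the flask is 12 and still converges in step 5. The fallback sets out from 7 and comes back at 13. Suzuki coupling of 7 with isopropenylboronic acid pinacol ester (Pd(PPh3)4, K3PO4, dioxane/water, 80 °C) gives 1,1-bis[3,5-dimethoxy-4-(methoxymethoxy)phenyl]-2,3-dimethylbuta-1,3-diene F1. Hydroboration of its terminal alkene (9-BBN, THF; then NaBO3·4H2O) gives racemic 4,4-bis[3,5-dimethoxy-4-(methoxymethoxy)phenyl]-2,3-dimethylbut-3-en-1-ol F2. Dess–Martin oxidation gives racemic 4,4-bis[3,5-dimethoxy-4-(methoxymethoxy)phenyl]-2,3-dimethylbut-3-enal F3. HCl in MeOH at 50 °C then effects Bradsher‑type cyclodehydration onto the cis aryl ring, aromatisation and MOM removal in one operation to give 13.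

Step 1 (bis‑arylation of methylglyoxal). Risks are attack at the position ortho/para to the methoxy groups instead of para to OH, ketol isomerisation of 3, and air oxidation of 4. The fallback sets out from 1 and comes back at 5, fixing the regiochemistry with a C–Br bond. Bromination of 1 para to OH (NBS, cat. NaH, CHCl3, −45 °C → rt) gives 4-bromo-2,6-dimethoxyphenol F4. MOM protection (MOMCl, i-Pr2NEt, CH2Cl2) gives 5-bromo-1,3-dimethoxy-2-(methoxymethoxy)benzene F5. Palladium‑catalysed mono‑α‑arylation of acetone with F5 ([Pd(cinnamyl)Cl]2, Mor‑DalPhos, Cs2CO3, acetone, 90 °C) gives 1-[3,5-dimethoxy-4-(methoxymethoxy)phenyl]propan-2-one F6. A second α‑arylation of F6 with F5 at the more acidic benzylic carbon (Pd(OAc)2, XPhos, Cs2CO3, toluene, 100 °C) gives 5.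

Step 3 (regioselective enol triflation). Kinetic deprotonation at the methyl group would give the terminal enol triflate, and the stabilised diaryl enolate may triflate slowly. The fallback sets out from 5 and comes back at 11; it fixes the double‑bond position by conjugation instead of by enolate control. Reduction of 5 (NaBH4, MeOH, 0 °C) gives racemic 1,1-bis[3,5-dimethoxy-4-(methoxymethoxy)phenyl]propan-2-ol F7. Dehydration with Burgess reagent (toluene, 70 °C) gives the conjugated 1,1-bis[3,5-dimethoxy-4-(methoxymethoxy)phenyl]prop-1-ene F8. Electrophilic vinylic bromination through the diaryl‑stabilised cation (NBS, CH2Cl2, −20 °C) gives 2-bromo-1,1-bis[3,5-dimethoxy-4-(methoxymethoxy)phenyl]prop-1-ene F9. F9 is then annulated with 8 under the step 4 conditions (Pd(OAc)2, LiCl, NaOAc, DMF, 100 °C) to give 11.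

**Further compounds**
F1 | step 4 | 1,1-bis[3,5-dimethoxy-4-(methoxymethoxy)phenyl]-2,3-dimethylbuta-1,3-diene | C=C(C)C(C)=C(c1cc(OC)c(OCOC)c(OC)c1)c1cc(OC)c(OCOC)c(OC)c1
F2 | step 4 | 4,4-bis[3,5-dimethoxy-4-(methoxymethoxy)phenyl]-2,3-dimethylbut-3-en-1-ol (racemic) | OCC(C)C(C)=C(c1cc(OC)c(OCOC)c(OC)c1)c1cc(OC)c(OCOC)c(OC)c1
F3 | step 4 | 4,4-bis[3,5-dimethoxy-4-(methoxymethoxy)phenyl]-2,3-dimethylbut-3-enal (racemic) | O=CC(C)C(C)=C(c1cc(OC)c(OCOC)c(OC)c1)c1cc(OC)c(OCOC)c(OC)c1
F4 | step 1 | 4-bromo-2,6-dimethoxyphenol | COc1cc(Br)cc(OC)c1O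
F5 | step 1 | 5-bromo-1,3-dimethoxy-2-(methoxymethoxy)benzene | COCOc1c(OC)cc(Br)cc1OC
F6 | step 1 | 1-[3,5-dimethoxy-4-(methoxymethoxy)phenyl]propan-2-one | CC(=O)Cc1cc(OC)c(OCOC)c(OC)c1
F7 | step 3 | 1,1-bis[3,5-dimethoxy-4-(methoxymethoxy)phenyl]propan-2-ol (racemic) | CC(O)C(c1cc(OC)c(OCOC)c(OC)c1)c1cc(OC)c(OCOC)c(OC)c1
F8 | step 3 | 1,1-bis[3,5-dimethoxy-4-(methoxymethoxy)phenyl]prop-1-ene | CC=C(c1cc(OC)c(OCOC)c(OC)c1)c1cc(OC)c(OCOC)c(OC)c1
F9 | step 3 | 2-bromo-1,1-bis[3,5-dimethoxy-4-(methoxymethoxy)phenyl]prop-1-ene | CC(Br)=C(c1cc(OC)c(OCOC)c(OC)c1)c1cc(OC)c(OCOC)c(OC)c1
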